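4 questions stand on these 3 flasks, and I answer them by counting turnovers.

| setting | ochre | blue | red |
|---|---|---|---|
| starting material | 0.10 M | 0.10 M | 0.10 M |
| coupling partner | 2.50 equiv | 2.50 equiv | 2.50 equiv |
| second substrate | 1.00 equiv | 1.00 equiv | 1.00 equiv |
| protic impurity | 0.0100 M | 0.0100 M | 0.0100 M |
| catalyst | 15 mol% | 15 mol% | 15 mol% |
| temperature | 60 °C | 80 °C | 40 °C |
| time | 4.0 d | 4.0 d | 4.0 d |

    starting material + coupling partner + catalyst → catalyst + target (k1 = 0.19 M⁻² min⁻¹, Ea1 = 56.0 kJ mol⁻¹)
    second substrate + coupling partner + catalyst → catalyst + second product (k2 = 0.78 M⁻² min⁻¹, Ea2 = 63.0 kJ mol⁻¹)
    coupling partner + protic impurity → quenched reagent (k3 = 0.079 M⁻¹ min⁻¹, Ea3 = 74.0 kJ mol⁻¹)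
    (constants at 60 °C)

* which flask leads in amount of target, in percent of the starting material charged ("all alike" within 1.5 percentage points) (ochre / blue / red / all alike)
* how much target is there at the end, in percent of the starting material charged: ochre
* how much target is there at the end, in percent of the starting material charged: blue
* how much target is there at the end, in percent of the starting material charged: red

- at 60 °C the constants are as listed, elsewhere as the activation energies make them

The bench rule says: partner in excess, so treat the starting material as pseudo-first-order and call the flask done after a few lifetimes. First I need the partner really there for it. In ochre the impurity lasts 50.6 min at the charged partner, and at the start the second substrate takes partner faster than the starting material does, so I book both as paid at once. That leaves 0.140 M of partner, with 0.0150 M of catalyst. The rule then gives, for ochre: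

lifetimes = first constant × catalyst × partner left × time = 2.30

yield = 90.0%

The rule stops working here. Partner left over starting material is 1.40, and the rule needs that ratio large, so that the partner stands still. Here the partner falls towards 0.0400 M as target forms. So I count on that floor. The turnover count, the first constant times catalyst times spare partner times time, is 0.657 for ochre. With both concentrations falling together, the law becomes:

yield = 1 − spare / (starting material × (e^count × partner left / starting material − 1))

ochre: count 0.657, yield 76.5%

blue: count 2.06, yield 96.0%

red: count 0.181, floor 40.9%

Red gets a floor, not a figure. Its second substrate has a lifetime of 1.01 d at the charged partner, a quarter of the time, and at the start the partner stands above the level I booked. My leader is blue.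

The forecast also names blue, with 78.5% for ochre, 96% for blue and 48% for red, holding that “the hottest flask gets furthest”. For ochre and red its figures sit above mine.

The simulation puts blue ahead, with 78.4% in ochre, 96.2% in blue and 47.9% in red.

What temperature does to the first step is the largest single effect on the spread: with it taken away, blue minus red goes from 48 percentage points to −6.5 points. That constant is what carries the count from 0.181 in red through 0.657 in ochre to 2.06 in blue. A flask like red kept at 55 °C has the count 0.483, which the law turns into 68.5%; that flask holds 71.5% of target.

(All constants are made up; the rest is arithmetic.)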